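**Retrosynthetic overview**

1. The strategy rests on the benzylic ether oxygen that joins C4 of unit A (the 6,8-dihydroxy-7-methoxyisochromanone) to C6 of the benzene ring of unit B (the 4,8-dihydroxy-7-methoxyisochromanone). On that ring the C6 ether oxygen, C7–OMe, C8–OH, the C8a carboxyl and the C4a side chain are contiguous, which is the pattern given by a 1,2,3-trioxygenated ketene acetal diene (C5 to C8) and a 2-alkynoate (C8a, C4a), so the ether can exist as an enol ether before either arene is made.
2. Last disconnections: both lactone O2–C1 bonds (to hydroxy methyl esters), then the benzene ring of unit B by Diels–Alder cycloaddition and aromatization between a ketene acetal diene carrying unit A on its 3-oxygen and a (4R,5R)-4,5-bis(silyloxy)hex-2-ynoate.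
3. The benzene ring of unit A is cut the same way into a 1,3-bis(silyloxy) ketene acetal diene and a (4S,5R)-ynoate whose carbinol oxygen already carries the 2,3-dimethoxycrotonate enol ether, made from the O–H so that the C4–O bond is never broken.
4. Both ynoates come from one ynone (methyl (R)-lactate plus methyl propiolate) by reduction with enantiomeric catalysts; the dienes and the enol ether donor come from methyl acetoacetate.
5. Ring order: benzene ring of unit A, benzene ring of unit B, then both six-membered lactone rings together.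

Key step: step 17

Remark: the tetrasubstituted enol ether double bonds formed on the way are expected as E/Z mixtures and are written without geometry, because both isomers lead to the same dienolate.
Remark: the sense of induction given for the two enantiomeric ruthenium catalysts follows the usual model for alkynyl ketones (alkynyl in the place of aryl) and is taken as an assumption.

**Route**

Step 1
Reactants: 1 methyl acetoacetate
Product: 2 methyl 2-diazo-3-oxobutanoate
Conditions: p-ABSA, Et3N, MeCN, 0 °C → rt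
Reagents that add atoms: 4-acetamidobenzenesulfonyl azide (p-ABSA), CC(=O)Nc1ccc(cc1)S(=O)(=O)N=[N+]=[N-]
Why: Regitz diazo transfer to the doubly activated methylene of a β-keto ester is a standard reaction.

Step 2
Reactants: 2 methyl 2-diazo-3-oxobutanoate
Product: 3 methyl 2-methoxy-3-oxobutanoate (racemic)
Conditions: Rh2(OAc)4 (1 mol%), MeOH (5 equiv), CH2Cl2, 40 °C
Reagents that add atoms: methanol, CO
Why: Rhodium carbenoid O–H insertion into an alcohol is the established route to 2-alkoxy-1,3-dicarbonyl compounds and should outpace Wolff rearrangement.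

Step 3
Reactants: 3 methyl 2-methoxy-3-oxobutanoate
Product: 4 methyl 2-methoxy-3-(trimethylsilyloxy)but-2-enoate
Conditions: TMSCl, Et3N, toluene, rt
Reagents that add atoms: chlorotrimethylsilane, C[Si](C)(C)Cl
Why: Silyl enol ether formation under equilibrating amine conditions should give the conjugated enol ether at the most acidic C2–H.

Step 4
Reactants: 4 methyl 2-methoxy-3-(trimethylsilyloxy)but-2-enoate
Product: 6 1,2-dimethoxy-1,3-bis(trimethylsilyloxy)buta-1,3-diene, via lithium dienolate 5 (not isolated)
Conditions: LiN(iPr)2, THF, −78 °C; TMSCl, −78 °C → rt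
Reagents that add atoms: chlorotrimethylsilane, C[Si](C)(C)Cl
Why: γ-Deprotonation of the silyl enol ether ester and O-silylation of the dienolate is the standard preparation of Chan-type 1,3-bis(silyloxy) ketene acetal dienes.

Step 5
Reactants: 3 methyl 2-methoxy-3-oxobutanoate
Product: 8 methyl 2,3-dimethoxybut-2-enoate, via methyl 2,3,3-trimethoxybutanoate 7 (not isolated)
Conditions: HC(OMe)3, H2SO4 (cat.), rt; then TsOH (cat.), 130 °C, MeOH distilled off
Reagents that add atoms: trimethyl orthoformate, COC(OC)OC
Why: Ketalisation with an orthoformate and acid-catalysed thermal loss of methanol toward the ester is the usual preparation of β-methoxy crotonates and should give the conjugated enol ether.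

Step 6
Reactants: 8 methyl 2,3-dimethoxybut-2-enoate
Product: 10 methyl 2,3-dimethoxybut-3-enoate (racemic), via lithium dienolate 9 (not isolated)
Conditions: LiN(iPr)2, THF/DMPU, −78 °C; then AcOH, −78 °C
Reagents that add atoms: none
Why: γ-Deprotonation gives the extended enolate, and kinetic protonation at the α-carbon (deconjugative protonation of an ester dienolate) should give the reactive 2-alkoxypropene-type isomer.

Step 7
Reactants: 11 methyl (R)-lactate
Product: 12 methyl (R)-2-(triethylsilyloxy)propanoate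
Conditions: TESCl, imidazole, CH2Cl2, 0 °C
Reagents that add atoms: chlorotriethylsilane, CC[Si](Cl)(CC)CC
Why: Standard O-silylation of a secondary alcohol, which does not touch the stereocentre.

Step 8
Reactants: 12 methyl (R)-2-(triethylsilyloxy)propanoate
Product: 13 (R)-N-methoxy-N-methyl-2-(triethylsilyloxy)propanamide
Conditions: MeNHOMe·HCl, iPrMgCl, THF, −20 °C
Reagents that add atoms: N,O-dimethylhydroxylamine hydrochloride, CNOC.Cl
Why: Aminolysis of the ester by the chloromagnesium amide is a standard Weinreb amide synthesis that should leave the α-stereocentre and the silyl ether intact.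

Step 9
Reactants: 13 (R)-N-methoxy-N-methyl-2-(triethylsilyloxy)propanamide; 14 methyl propiolate
Product: 17 methyl (5R)-4-oxo-5-(triethylsilyloxy)hex-2-ynoate, via methyl 3-lithiopropiolate 15 (not isolated), via lithium alkoxide adduct 16 (not isolated)
Conditions: 14, LiN(SiMe3)2, THF, −78 °C; then 13, −78 °C; AcOH, −78 °C, then cold aq. citric acid
Reagents that add atoms: none
Why: Acylation of a lithium acetylide by a Weinreb amide stops at the chelated tetrahedral adduct, the low temperature keeps the lithiated propiolate intact, and the cold acidic quench protonates the liberated amine before it can add to the ynone.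

Step 10
Reactants: 17 methyl (5R)-4-oxo-5-(triethylsilyloxy)hex-2-ynoate
Product: 18 methyl (4S,5R)-4-hydroxy-5-(triethylsilyloxy)hex-2-ynoate
Conditions: Ru[(R,R)-TsDPEN](p-cymene) (2 mol%), iPrOH, rt
Reagents that add atoms: none
Why: Noyori asymmetric transfer hydrogenation of an alkynyl ketone under base-free conditions, in which the (R,R) catalyst should deliver hydride under catalyst control to the face that gives the 4S (anti) carbinol next to the 5R silyloxy centre.

Step 11
Reactants: 17 methyl (5R)-4-oxo-5-(triethylsilyloxy)hex-2-ynoate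
Product: 19 methyl (4R,5R)-4-hydroxy-5-(triethylsilyloxy)hex-2-ynoate
Conditions: Ru[(S,S)-TsDPEN](p-cymene) (2 mol%), iPrOH, rt
Reagents that add atoms: none
Why: The same Noyori transfer hydrogenation with the enantiomeric catalyst should give the 4R (syn) carbinol, again under catalyst control.

Step 12
Reactants: 19 methyl (4R,5R)-4-hydroxy-5-(triethylsilyloxy)hex-2-ynoate
Product: 20 methyl (4R,5R)-4-(tert-butyldimethylsilyloxy)-5-(triethylsilyloxy)hex-2-ynoate
Conditions: TBSOTf, 2,6-lutidine, CH2Cl2, −78 → 0 °C
Reagents that add atoms: tert-butyldimethylsilyl trifluoromethanesulfonate, CC(C)(C)[Si](C)(C)OS(=O)(=O)C(F)(F)F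
Why: A silyl triflate with a hindered, non-nucleophilic base silylates the secondary propargylic alcohol without conjugate addition to the ynoate and without touching a stereocentre.

Step 13
Reactants: 18 methyl (4S,5R)-4-hydroxy-5-(triethylsilyloxy)hex-2-ynoate; 10 methyl 2,3-dimethoxybut-3-enoate
Product: 22 methyl (4S,5R)-4-[(3,4-dimethoxy-4-oxobut-2-en-2-yl)oxy]-5-(triethylsilyloxy)hex-2-ynoate, via mixed methyl ketal 21 (not isolated)
Conditions: 10 (4 equiv), PPTS (5 mol%), CH2Cl2, 0 °C; then iPr2NEt, TMSOTf, −20 → 0 °C; then PPTS (cat.), CH2Cl2, rt (draws any exo-methylene isomer into the conjugated enoate)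
Reagents that add atoms: none
Why: Acid-catalysed Markovnikov addition of the carbinol O–H to the 1,1-disubstituted enol ether (mixed ketal formation as with 2-methoxypropene), then silyl triflate/amine elimination of methanol from the ketal with loss of the less hindered methoxy group and of the proton next to the ester, should give the enol ether without base acting on the ynoate and without breaking the carbinol C4–O bond, so the 4S centre is retained.

Step 14
Reactants: 22 methyl (4S,5R)-4-[(3,4-dimethoxy-4-oxobut-2-en-2-yl)oxy]-5-(triethylsilyloxy)hex-2-ynoate; 6 1,2-dimethoxy-1,3-bis(trimethylsilyloxy)buta-1,3-diene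
Product: 24 methyl 2-{(1S,2R)-1-[(3,4-dimethoxy-4-oxobut-2-en-2-yl)oxy]-2-(triethylsilyloxy)propyl}-4,6-dihydroxy-5-methoxybenzoate, via cyclohexadiene cycloadduct 23 (not isolated)
Conditions: 6 (2 equiv), toluene, 80 °C; then MeOH, SiO2, rt
Reagents that add atoms: none
Why: Normal-demand Diels–Alder reaction of the ketene acetal diene with the ynoate (CH2 terminus to the β-carbon), then aromatization by collapse of the silyl methyl ketal and methanolysis of the aryl silyl ethers; the tetrasubstituted push–pull enoate is no dienophile and 80 °C should stay below the onset of propargyl Claisen (Saucy–Marbet) rearrangement.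

Step 15
Reactants: 24 methyl 2-{(1S,2R)-1-[(3,4-dimethoxy-4-oxobut-2-en-2-yl)oxy]-2-(triethylsilyloxy)propyl}-4,6-dihydroxy-5-methoxybenzoate
Product: 25 methyl 4,6-bis(tert-butyldimethylsilyloxy)-2-{(1S,2R)-1-[(3,4-dimethoxy-4-oxobut-2-en-2-yl)oxy]-2-(triethylsilyloxy)propyl}-5-methoxybenzoate
Conditions: TBSOTf, 2,6-lutidine, CH2Cl2, 0 °C → rt
Reagents that add atoms: tert-butyldimethylsilyl trifluoromethanesulfonate, CC(C)(C)[Si](C)(C)OS(=O)(=O)C(F)(F)F
Why: Silyl triflate silylation should cover both phenols, including the hindered hydrogen-bonded one next to the ester, so that the strong base of the next step meets no acidic O–H.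

Step 16
Reactants: 25 methyl 4,6-bis(tert-butyldimethylsilyloxy)-2-{(1S,2R)-1-[(3,4-dimethoxy-4-oxobut-2-en-2-yl)oxy]-2-(triethylsilyloxy)propyl}-5-methoxybenzoate
Product: 27 methyl 4,6-bis(tert-butyldimethylsilyloxy)-2-{(1S,2R)-1-{[3,4-dimethoxy-4-(trimethylsilyloxy)buta-1,3-dien-2-yl]oxy}-2-(triethylsilyloxy)propyl}-5-methoxybenzoate, via lithium dienolate 26 (not isolated)
Conditions: LiN(iPr)2, THF, −78 °C; TMSCl, −78 → 0 °C; crude, used at once
Reagents that add atoms: chlorotrimethylsilane, C[Si](C)(C)Cl
Why: γ-Deprotonation of a β-alkoxy crotonate and O-silylation of the dienolate is the standard route to Brassard-type dienes, and the twisted, di-ortho-substituted benzoate should resist both addition and lateral benzylic deprotonation, so the 4S centre is not touched.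

Step 17
Reactants: 27 the ketene acetal diene carrying unit A; 20 methyl (4R,5R)-4-(tert-butyldimethylsilyloxy)-5-(triethylsilyloxy)hex-2-ynoate
Product: 29 methyl 4-{(1S,2R)-1-[3,5-bis(tert-butyldimethylsilyloxy)-4-methoxy-2-(methoxycarbonyl)phenyl]-2-(triethylsilyloxy)propoxy}-2-[(1R,2R)-1-(tert-butyldimethylsilyloxy)-2-(triethylsilyloxy)propyl]-6-hydroxy-5-methoxybenzoate, via cyclohexadiene cycloadduct 28 (not isolated)
Conditions: 27 (1.3 equiv), toluene (2 M), 100 °C, sealed tube; then MeOH, SiO2, rt
Reagents that add atoms: none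
Why: The triply oxygen-substituted diene 27 should add to the polarised ynoate 20 in a normal-demand, asynchronous [4+2] cycloaddition in which the unhindered CH2 terminus bonds to the β-carbon (future C5–C4a) and the ketene acetal carbon to the α-carbon (future C8–C8a). The closest known reaction type is the Diels–Alder benzannulation of 1-alkoxy-1-silyloxy-3-oxybutadienes (Brassard- and Chan-type dienes) with 2-alkynoates, which gives resorcylate esters. The benzene ring of unit B is thus closed by intermolecular [4+2] cycloaddition and made aromatic by irreversible collapse of the silyl methyl ketal of cycloadduct 28 (loss of methanol and of the trimethylsilyl group), directly onto the ether oxygen that already sits on C4 of unit A. No stereocentre is created, since the ketal carbon of 28 disappears on aromatization and the four existing centres lie outside the reacting atoms. Only regioselectivity is needed, and it is secured by the match between the nucleophilic CH2 terminus of the ketene acetal diene and the electrophilic β-carbon of the ynoate, which places the ester next to the new C8 hydroxyl and the ether oxygen at C6. The benzylic C4–O bond is only a spectator substituent of the diene and a benzyl vinyl ether has no easy [3,3] pathway, so ionisation, elimination or rearrangement at C4 is avoided; the cost is the steric demand of both partners, met by high concentration and heat.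

Step 18
Reactants: 29 the bis-benzoate
Product: 31 (3R,4S)-6,8-bis(tert-butyldimethylsilyloxy)-4-{[(3R,4R)-4-(tert-butyldimethylsilyloxy)-8-hydroxy-7-methoxy-3-methyl-1-oxoisochroman-6-yl]oxy}-7-methoxy-3-methylisochroman-1-one, via dihydroxy diester 30 (not isolated)
Conditions: PPTS, MeOH/CH2Cl2, 0 °C → rt; then CSA (cat.), toluene, 60 °C
Reagents that add atoms: none
Why: Triethylsilyl ethers are cleaved by mildly acidic methanol well before secondary or aryl tert-butyldimethylsilyl ethers, and each freed C3 hydroxyl should then close a six-membered lactone on the neighbouring methyl ester by acid-catalysed transesterification, while the still silylated C4 oxygen of unit B cannot form the competing five-membered phthalide.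

Step 19
Reactants: 31 the silyl-protected bis-lactone
Product: 32 (3R,4S)-4-{[(3R,4R)-4,8-dihydroxy-7-methoxy-3-methyl-1-oxoisochroman-6-yl]oxy}-6,8-dihydroxy-7-methoxy-3-methylisochroman-1-one (CNP0139537.4)
Conditions: HF·pyridine, pyridine, THF, 0 °C → rt
Reagents that add atoms: none
Why: Pyridine-buffered fluoride desilylation should remove the two aryl and the one secondary silyl ether without opening the lactones or ionising the benzylic aryl ether.

**Compound list**

1 | methyl acetoacetate | CC(=O)CC(=O)OC | starting material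
2 | methyl 2-diazo-3-oxobutanoate | CC(=O)C(=[N+]=[N-])C(=O)OC | intermediate
3 | methyl 2-methoxy-3-oxobutanoate (racemic) | CC(=O)C(OC)C(=O)OC | intermediate
4 | methyl 2-methoxy-3-(trimethylsilyloxy)but-2-enoate | CC(O[Si](C)(C)C)=C(OC)C(=O)OC | intermediate
5 | lithium 1,2-dimethoxy-3-(trimethylsilyloxy)buta-1,3-dien-1-olate | [Li+].[O-]C(OC)=C(OC)C(=C)O[Si](C)(C)C | intermediate
6 | 1,2-dimethoxy-1,3-bis(trimethylsilyloxy)buta-1,3-diene | C=C(O[Si](C)(C)C)C(OC)=C(OC)O[Si](C)(C)C | intermediate
7 | methyl 2,3,3-trimethoxybutanoate (racemic) | CC(OC)(OC)C(OC)C(=O)OC | intermediate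
8 | methyl 2,3-dimethoxybut-2-enoate (E/Z) | CC(OC)=C(OC)C(=O)OC | intermediate
9 | lithium 1,2,3-trimethoxybuta-1,3-dien-1-olate | [Li+].[O-]C(OC)=C(OC)C(=C)OC | intermediate
10 | methyl 2,3-dimethoxybut-3-enoate (racemic) | C=C(OC)C(OC)C(=O)OC | intermediate
11 | methyl (R)-lactate | O[C@H](C)C(=O)OC | starting material
12 | methyl (R)-2-(triethylsilyloxy)propanoate | CC[Si](CC)(CC)O[C@H](C)C(=O)OC | intermediate
13 | (R)-N-methoxy-N-methyl-2-(triethylsilyloxy)propanamide | CC[Si](CC)(CC)O[C@H](C)C(=O)N(C)OC | intermediate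
14 | methyl propiolate | C#CC(=O)OC | starting material
15 | methyl 3-lithiopropiolate | [Li+].[C-]#CC(=O)OC | intermediate
16 | lithium alkoxide adduct of 15 to the amide carbonyl of 13 (new carbinolamine centre undefined) | CC[Si](CC)(CC)O[C@H](C)C([O-])(C#CC(=O)OC)N(C)OC.[Li+] | intermediate
17 | methyl (5R)-4-oxo-5-(triethylsilyloxy)hex-2-ynoate | CC[Si](CC)(CC)O[C@H](C)C(=O)C#CC(=O)OC | intermediate
18 | methyl (4S,5R)-4-hydroxy-5-(triethylsilyloxy)hex-2-ynoate (anti) | CC[Si](CC)(CC)O[C@H](C)[C@H](C#CC(=O)OC)O | intermediate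
19 | methyl (4R,5R)-4-hydroxy-5-(triethylsilyloxy)hex-2-ynoate (syn) | CC[Si](CC)(CC)O[C@H](C)[C@@H](C#CC(=O)OC)O | intermediate
20 | methyl (4R,5R)-4-(tert-butyldimethylsilyloxy)-5-(triethylsilyloxy)hex-2-ynoate | CC[Si](CC)(CC)O[C@H](C)[C@@H](C#CC(=O)OC)O[Si](C)(C)C(C)(C)C | intermediate
21 | methyl (4S,5R)-4-[(2,3,4-trimethoxy-4-oxobutan-2-yl)oxy]-5-(triethylsilyloxy)hex-2-ynoate (mixed methyl ketal, diastereomer mixture) | CC[Si](CC)(CC)O[C@H](C)[C@H](C#CC(=O)OC)OC(C)(OC)C(OC)C(=O)OC | intermediate
22 | methyl (4S,5R)-4-[(3,4-dimethoxy-4-oxobut-2-en-2-yl)oxy]-5-(triethylsilyloxy)hex-2-ynoate (E/Z) | CC[Si](CC)(CC)O[C@H](C)[C@H](C#CC(=O)OC)OC(C)=C(OC)C(=O)OC | intermediate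
23 | cyclohexa-1,4-diene cycloadduct of 22 and 6 (ring: CH2, C(OSiMe3)=C(OMe), C(OMe)(OSiMe3), C(CO2Me)=C bearing the side chain) | CC[Si](CC)(CC)O[C@H](C)[C@H](C1=C(C(=O)OC)C(OC)(O[Si](C)(C)C)C(OC)=C(O[Si](C)(C)C)C1)OC(C)=C(OC)C(=O)OC | intermediate
24 | methyl 2-{(1S,2R)-1-[(3,4-dimethoxy-4-oxobut-2-en-2-yl)oxy]-2-(triethylsilyloxy)propyl}-4,6-dihydroxy-5-methoxybenzoate | CC[Si](CC)(CC)O[C@H](C)[C@H](c1cc(O)c(OC)c(O)c1C(=O)OC)OC(C)=C(OC)C(=O)OC | intermediate
25 | methyl 4,6-bis(tert-butyldimethylsilyloxy)-2-{(1S,2R)-1-[(3,4-dimethoxy-4-oxobut-2-en-2-yl)oxy]-2-(triethylsilyloxy)propyl}-5-methoxybenzoate | CC[Si](CC)(CC)O[C@H](C)[C@H](c1cc(O[Si](C)(C)C(C)(C)C)c(OC)c(O[Si](C)(C)C(C)(C)C)c1C(=O)OC)OC(C)=C(OC)C(=O)OC | intermediate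
26 | lithium dienolate of 25 (γ-deprotonated crotonate) | CC[Si](CC)(CC)O[C@H](C)[C@H](c1cc(O[Si](C)(C)C(C)(C)C)c(OC)c(O[Si](C)(C)C(C)(C)C)c1C(=O)OC)OC(=C)C(OC)=C(OC)[O-].[Li+] | intermediate
27 | methyl 4,6-bis(tert-butyldimethylsilyloxy)-2-{(1S,2R)-1-{[3,4-dimethoxy-4-(trimethylsilyloxy)buta-1,3-dien-2-yl]oxy}-2-(triethylsilyloxy)propyl}-5-methoxybenzoate | CC[Si](CC)(CC)O[C@H](C)[C@H](c1cc(O[Si](C)(C)C(C)(C)C)c(OC)c(O[Si](C)(C)C(C)(C)C)c1C(=O)OC)OC(=C)C(OC)=C(OC)O[Si](C)(C)C | intermediate
28 | cyclohexa-1,4-diene cycloadduct of 27 and 20 (ring: CH2, C(O–unit A)=C(OMe), C(OMe)(OSiMe3), C(CO2Me)=C bearing the bis(silyloxy)propyl chain) | CC[Si](CC)(CC)O[C@H](C)[C@H](c1cc(O[Si](C)(C)C(C)(C)C)c(OC)c(O[Si](C)(C)C(C)(C)C)c1C(=O)OC)OC1=C(OC)C(OC)(O[Si](C)(C)C)C(C(=O)OC)=C(C1)[C@@H](O[Si](C)(C)C(C)(C)C)[C@@H](C)O[Si](CC)(CC)CC | intermediate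
29 | methyl 4-{(1S,2R)-1-[3,5-bis(tert-butyldimethylsilyloxy)-4-methoxy-2-(methoxycarbonyl)phenyl]-2-(triethylsilyloxy)propoxy}-2-[(1R,2R)-1-(tert-butyldimethylsilyloxy)-2-(triethylsilyloxy)propyl]-6-hydroxy-5-methoxybenzoate | CC[Si](CC)(CC)O[C@H](C)[C@H](c1cc(O[Si](C)(C)C(C)(C)C)c(OC)c(O[Si](C)(C)C(C)(C)C)c1C(=O)OC)Oc1cc([C@@H](O[Si](C)(C)C(C)(C)C)[C@@H](C)O[Si](CC)(CC)CC)c(C(=O)OC)c(O)c1OC | intermediate
30 | dihydroxy diester (29 with both triethylsilyl ethers replaced by OH) | O[C@H](C)[C@H](c1cc(O[Si](C)(C)C(C)(C)C)c(OC)c(O[Si](C)(C)C(C)(C)C)c1C(=O)OC)Oc1cc([C@@H](O[Si](C)(C)C(C)(C)C)[C@@H](C)O)c(C(=O)OC)c(O)c1OC | intermediate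
31 | (3R,4S)-6,8-bis(tert-butyldimethylsilyloxy)-4-{[(3R,4R)-4-(tert-butyldimethylsilyloxy)-8-hydroxy-7-methoxy-3-methyl-1-oxoisochroman-6-yl]oxy}-7-methoxy-3-methylisochroman-1-one | COc1c(O[Si](C)(C)C(C)(C)C)cc2c(c1O[Si](C)(C)C(C)(C)C)C(=O)O[C@H](C)[C@H]2Oc1cc2c(c(O)c1OC)C(=O)O[C@H](C)[C@@H]2O[Si](C)(C)C(C)(C)C | intermediate
32 | (3R,4S)-4-{[(3R,4R)-4,8-dihydroxy-7-methoxy-3-methyl-1-oxoisochroman-6-yl]oxy}-6,8-dihydroxy-7-methoxy-3-methylisochroman-1-one (CNP0139537.4) | COc1c(O)cc2c(c1O)C(=O)O[C@H](C)[C@H]2Oc1cc2c(c(O)c1OC)C(=O)O[C@H](C)[C@@H]2O | target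

**Step count and risks**

Total step count: 19.
Longest linear sequence: 11 steps (steps 7, 8, 9, 10, 13, 14, 15, 16, 17, 18, 19 from methyl (R)-lactate; the chain 1, 2, 5, 6, 13 to 19 from methyl acetoacetate is equally long).

Steps most likely to fail:

Step 17. The cycloaddition may be too slow for steric reasons (branched β-carbon of the ynoate, bulky 3-alkoxy group on the diene), so that the silyl ketene acetal is lost to desilylation or O-to-C silyl migration before it has reacted. The fallback replaces the ynoate by the far more electrophilic alkynal and restores the ester afterwards. It sets out from 20 and comes back at 29. Reduction of 20 with iBu2AlH (CH2Cl2, −78 °C) should give (4R,5R)-4-(tert-butyldimethylsilyloxy)-5-(triethylsilyloxy)hex-2-yn-1-ol F1, and oxidation with MnO2 (CH2Cl2, rt) should give (4R,5R)-4-(tert-butyldimethylsilyloxy)-5-(triethylsilyloxy)hex-2-ynal F2. Thermal cycloaddition of F2 with 27 (toluene, rt to 40 °C, no Lewis acid, so that the triple bond and not the formyl group acts as dienophile) should give the cyclohexadiene cycloadduct F3, which on methanolysis over SiO2 should aromatise to the 2-formyl analogue of 29 F4. Pinnick oxidation (NaClO2, NaH2PO4, 2-methyl-2-butene, tBuOH/H2O) should then give the corresponding benzoic acid F5, and TMSCHN2 in toluene/MeOH should esterify it to 29.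

Step 13. Acid-catalysed isomerisation of the reactive enol ether 10 to its conjugated isomer 8 may outrun its capture by the hindered, electron-poor alcohol 18, or the mixed ketal may ionise with loss of the wrong alkoxy group and return 18. The fallback is the direct thermodynamic transetherification, which sets out from 18 and 8 and comes back at 22 without any new compound. Alcohol 18 and an excess of 8 would be heated with catalytic CSA in toluene at or below 80 °C, methanol being taken up continuously by 5 Å molecular sieves in a Soxhlet thimble so that the triethylsilyl ether does not meet acidic methanol and the temperature stays below the onset of propargyl Claisen rearrangement.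

Step 9. The lithiated propiolate may decompose before it acylates the amide, and the N,O-dimethylhydroxylamine set free on quench may add to the very electrophilic ynone. The fallback builds the ynone by aldehyde addition and oxidation, sets out from 12 and comes back at 17. Reduction of 12 with iBu2AlH (CH2Cl2, −78 °C) should give (R)-2-(triethylsilyloxy)propanal F6. Addition of 15 (from 14 and LiN(SiMe3)2, THF, −78 °C), which is fast with aldehydes, should give methyl (5R)-4-hydroxy-5-(triethylsilyloxy)hex-2-ynoate as a mixture of C4 epimers F7. Oxidation with Dess–Martin periodinane and NaHCO3 in CH2Cl2 should then give 17.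

**Further compounds**

F1 | step 17 | (4R,5R)-4-(tert-butyldimethylsilyloxy)-5-(triethylsilyloxy)hex-2-yn-1-ol | CC[Si](CC)(CC)O[C@H](C)[C@@H](C#CCO)O[Si](C)(C)C(C)(C)C
F2 | step 17 | (4R,5R)-4-(tert-butyldimethylsilyloxy)-5-(triethylsilyloxy)hex-2-ynal | CC[Si](CC)(CC)O[C@H](C)[C@@H](C#CC=O)O[Si](C)(C)C(C)(C)C
F3 | step 17 | cyclohexa-1,4-diene cycloadduct of 27 and F2 | CC[Si](CC)(CC)O[C@H](C)[C@H](c1cc(O[Si](C)(C)C(C)(C)C)c(OC)c(O[Si](C)(C)C(C)(C)C)c1C(=O)OC)OC1=C(OC)C(OC)(O[Si](C)(C)C)C(C=O)=C(C1)[C@@H](O[Si](C)(C)C(C)(C)C)[C@@H](C)O[Si](CC)(CC)CC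
F4 | step 17 | 2-formyl analogue of 29 (CHO in place of the CO2Me of unit B) | CC[Si](CC)(CC)O[C@H](C)[C@H](c1cc(O[Si](C)(C)C(C)(C)C)c(OC)c(O[Si](C)(C)C(C)(C)C)c1C(=O)OC)Oc1cc([C@@H](O[Si](C)(C)C(C)(C)C)[C@@H](C)O[Si](CC)(CC)CC)c(C=O)c(O)c1OC
F5 | step 17 | benzoic acid corresponding to 29 (CO2H in place of the CO2Me of unit B) | CC[Si](CC)(CC)O[C@H](C)[C@H](c1cc(O[Si](C)(C)C(C)(C)C)c(OC)c(O[Si](C)(C)C(C)(C)C)c1C(=O)OC)Oc1cc([C@@H](O[Si](C)(C)C(C)(C)C)[C@@H](C)O[Si](CC)(CC)CC)c(C(=O)O)c(O)c1OC
F0 | step 13 | none | none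
F6 | step 9 | (R)-2-(triethylsilyloxy)propanal | CC[Si](CC)(CC)O[C@H](C)C=O
F7 | step 9 | methyl (5R)-4-hydroxy-5-(triethylsilyloxy)hex-2-ynoate (C4 epimers) | CC[Si](CC)(CC)O[C@H](C)C(O)C#CC(=O)OC
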